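Midnight has half the partner of dusk and twice the time, so I ask whether the two cancel.

| setting | beta | gamma | zeta | theta | dusk | midnight |
|---|---|---|---|---|---|---|
| starting material | 0.056 M | 0.056 M | 0.056 M | 0.056 M | 0.056 M | 0.056 M |
| partner | 5 equiv | 5 equiv | 5 equiv | 4.2 equiv | 5.00 equiv | 2.50 equiv |
| protic impurity | 0.0062 M | 0.0084 M | 0.012 M | 0.0112 M | 0.0112 M | 0.00600 M |
| remark | run made earlier | run made earlier | run made earlier | run made earlier |  |  |
| time |  |  |  |  | 25 h | 50 h |

| run | time / h | target / % | starting material / % |
|---|---|---|---|
| beta | 2.50 | 26 | 48 |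
| beta | 5.00 | 54 | 28 |
| beta | 8.00 | 71 | 15 |
| beta | 10.0 | 79 | 10 |
| beta | 12.0 | 83 | 6 |
| gamma | 1.00 | 5 | 74 |
| gamma | 3.00 | 32 | 42 |
| gamma | 6.00 | 60 | 19 |
| gamma | 8.00 | 72 | 14 |
| gamma | 12.0 | 86 | 7 |
| zeta | 1.00 | 4 | 74 |
| zeta | 2.00 | 17 | 55 |
| zeta | 4.00 | 42 | 35 |
| zeta | 6.00 | 60 | 23 |
| zeta | 12.0 | 82 | 6 |
| theta | 2.50 | 25 | 50 |
| theta | 5.00 | 46 | 30 |
| theta | 8.00 | 69 | 16 |
| theta | 10.0 | 73 | 16 |
| theta | 12.0 | 82 | 7 |

(scatter of a reading: 1.5 percentage points)

- what was read earlier has a scatter of 1.5 percentage points, one standard deviation

* the winner by amount of target, in percent of the starting material charged; "neither" if no more than 2 percentage points parts them (dusk / midnight / neither)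
* how much target is there at the end, in percent of the starting material charged: dusk
* how much target is there at the end, in percent of the starting material charged: midnight

In the beta run, with partner in excess, I read the starting material as a pseudo-first-order decay: it falls from 28% to 6% between 5.00 h and 12.0 h, which gives a rate k of 0.220 h⁻¹. I assume k scales with the partner concentration. Then the number I carry is n, the lifetimes a flask receives: k, scaled by its charged partner concentration over that of beta, times its time. For dusk, n is 5.50, and for midnight it is 5.50. So I expect the same starting material left in each, e to the power −n, or 0.408%, and near-complete conversion in both.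

The forecast gives 97% for dusk, 95.5% for midnight and the winner neither: “The difference is within 2 points, so neither wins.”

Dusk gives 94.3% and midnight 94.8%, so the winner is neither. Starting material left is 0.699% in dusk and 0.536% in midnight.

    partner + protic impurity → quenched reagent (k = 0.640 M⁻¹ min⁻¹)
    starting material ⇌ tautomer (K = 1.30, k = 0.00600 min⁻¹)
    starting material + partner ⇌ isomer of the product (K = 5.60 M⁻¹, k = 7.20 × 10⁻⁴ M⁻¹ min⁻¹)
    tautomer → side product (k = 8.30 × 10⁻⁵ min⁻¹)
    partner + tautomer → target (k = 0.0360 M⁻¹ min⁻¹)

The neighbouring flask is midnight made at 0.034 M of starting material, with the equivalents of partner and the time held, so its partner concentration falls too. Its n is 3.34, smaller than that of midnight, and e to the power −n gives 3.54% left. At the end the neighbouring flask holds 2.1% starting material and 2.31% tautomer. Its target is 90.6%, which is 4.2 percentage points below midnight, wider than the margin of 2 points.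

Readings and results were computed for an exercise, noise included.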